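Where does this flask stop, now that its protic impurity may take more partner than the excess holds?

all flasks: substrate 0.035 M

| run | partner | protic impurity | remark | time |
|---|---|---|---|---|
| oak | 1.1 equiv | 3.5 mM | run made earlier |  |
| maple | 1.1 equiv | 14 mM | run made earlier |  |
| flask | 1.10 equiv | 7.00 mM |  | 2.0 d |

| run | time / h | substrate / % | target / % | isomer of the product / % |
|---|---|---|---|---|
| oak | 6.00 | 25.3 | 7.4 | 61.7 |
| oak | 12.0 | 19.2 | 4.1 | 67.4 |
| oak | 15.0 | 19.0 | 3.7 | 70.0 |
| oak | 20.0 | 19.5 | 4.9 | 70.2 |
| oak | 30.0 | 18.2 | 5.7 | 71.9 |
| oak | 40.0 | 18.7 | 4.4 | 71.6 |
| maple | 6.00 | 34.2 | 5.5 | 48.8 |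
| maple | 12.0 | 32.9 | 5.4 | 54.7 |
| maple | 15.0 | 32.1 | 4.1 | 55.2 |
| maple | 20.0 | 33.1 | 1.3 | 53.4 |
| maple | 30.0 | 32.0 | 5.5 | 55.2 |
| maple | 40.0 | 32.9 | 4.1 | 55.5 |

(each reading ± 1 percentage point)

- the earlier runs were read with a standard deviation of 1 percentage point
- the reaction counts as stopped when no species that holds the substrate changes by six tenths of a point or more over the second half of the time
- what has gone from substrate into another species counts as reacted, even if it can come back

- why nothing more happens at 2.0 d, or that something still does (it is still moving / forward and back rates have come level / the partner has run out first / all of the substrate has reacted)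
- conversion of substrate at 2.0 d
- amount of target at 2.0 d, in percent of the substrate charged
- amount of isomer of the product at 2.0 d, in percent of the substrate charged
- amount of target if the flask were left three thousand times as long, in percent of the substrate charged

Both runs are flat from about 15.0 h on, and I take the impurity to cost partner mole for mole. Oak's impurity, 3.5 mM, matches its excess of 3.50 mM, which makes oak the crossing. The flask lies beyond it: 7.00 mM is more than the excess, so the 31.5 mM that survives is less than the substrate, and on the charge partner is the limiting reagent.

From the last readings, c(target) + c(isomer) over c(substrate)·c(free partner) reads 484 /M in oak and 498 /M in maple. I carry their mean, 491 /M, as K, the free-partner constant: products over substrate times partner left free. The readings also lack a share of substrate, on average 0.256 of the substrate standing. Solving K with both balances, I get 25.1 mM of products, and the flask's books close: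

| Partner in the flask | Amount |
|---|---|
| charged | 38.5 mM |
| to protic impurity | 7.00 mM |
| into target and isomer | 25.1 mM |
| left free | 6.40 mM |

My conversion is 77.4 %, with products at 71.6 % of the substrate.

The forecast says forward and back rates have come level, with conversion 77.3 %, target 4.6 %, isomer 67 % and, far later, target 4.6 %; its conversion differs from mine in the last digit. It reads the constant from the same runs, “which supports a true equilibrium”.

The flask gives forward and back rates have come level, with conversion 77.3 %, target 4.17 %, isomer 67.0 % and, far later, target 4.17 %.

    substrate + partner ⇌ target (K = 28.0 /M, k = 0.743 /M/min)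
    substrate ⇌ dormant form (K = 0.270, k = 0.0141 /min)
    partner + protic impurity → quenched reagent (k = 3.03 /M/min)
    substrate + partner ⇌ isomer of the product (K = 450 /M, k = 0.373 /M/min)

The relaxation half-life between substrate + partner and the isomer, by that step alone with both directions together, is 0.0771 d at the asked time, short against 2.0 d. The isomer stands at 66.9 % after 1.00 d and 67.0 % after 2.00 d. These amounts put K at 478 /M in this flask. In a neighbour flask with 0.0088 M of substrate at the same equivalents, 7.00 mM quenched and 2.68 mM of partner surviving, the carried K gives products of 22.2 %, and that flask holds 22.0 %.

The earlier runs and the new flask are calculated for substances that don't exist, and the scatter is random.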